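**Retrosynthetic overview**

1. Numbering as in the target: oxolane (ring C) O1, C2 (carries ring A), C3 (carries C9H2OAc), C4 (carries OH and C7'H2–ring B), C5H2. Last moves: benzyl ether hydrogenolysis, C9 acetylation, desilylation; the C7'–ring B bond comes from opening a C4 spiro-oxirane with the arylmagnesium reagent made from 1.
2. The oxirane derives from the geminal diester at C4 of oxolane 8: one ester is excised and replaced by OH (dealkoxycarbonylation, then enolate hydroxylation anti to C9), the other is reduced and becomes C7'.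
3. Key disconnection: 8 ⇒ cis-cyclopropane 6 (C2–C3–C4) + formaldehyde 7; O1–C2 and C5–C4 are made together in one Lewis-acid (3+2) annulation.
4. Enabling feature: ring A, para-oxygenated, sits on C2 and stabilises positive charge there, while C4 can carry two esters; the C2–C4 bond of a cyclopropane C2–C3–C4 is therefore a donor–acceptor bond, and the unsubstituted C5H2–O1 unit is a formaldehyde unit.
5. 6 ⇒ (Z)-alkene 4 + malonate carbene (ylide 5), asymmetric; 4 ⇒ aryl bromide 1 + alkyne 2. Ring order: cyclopropane (step 3), ring C (step 4), oxirane (step 8, opened in step 9); rings A and B are bought.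

Key step: step 4

Assumption: ylide 5 is taken as a catalogue reagent (otherwise made in one operation from dimethyl malonate, PhI(OAc)2 and KOH), and formaldehyde 7 is supplied as its solid polymer paraformaldehyde, which releases the monomer under the Lewis-acidic conditions of step 4.

**Route**

Step 1
Reactants: 1 1-(benzyloxy)-4-bromo-2-methoxybenzene; 2 tert-butyl(diphenyl)(prop-2-yn-1-yloxy)silane
Product: 3 tert-butyl({3-[4-(benzyloxy)-3-methoxyphenyl]prop-2-yn-1-yl}oxy)diphenylsilane
Conditions: PdCl2(MeCN)2 (2 mol%), XPhos (6 mol%), Cs2CO3, MeCN, 80 °C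
Reagents that add atoms: none
Why: Copper-free Sonogashira coupling, which should tolerate the electron-rich aryl bromide with the bulky biaryl phosphine and leaves the silyl and benzyl ethers untouched; no stereocentre is formed.

Step 2
Reactants: 3 aryl alkyne
Product: 4 tert-butyl({(2Z)-3-[4-(benzyloxy)-3-methoxyphenyl]prop-2-en-1-yl}oxy)diphenylsilane
Conditions: H2 (1 atm), Pd/CaCO3 poisoned with Pb(OAc)2, quinoline, EtOAc, rt
Reagents that add atoms: none
Why: Semi-hydrogenation over poisoned palladium delivers both hydrogens to one face of the alkyne and should give the (Z)-alkene, the aryl benzyl ether being stable on this deactivated catalyst.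

Step 3
Reactants: 4 (Z)-alkene; 5 dimethyl 2-(phenyl-λ3-iodanylidene)propanedioate
Product: 6 dimethyl (2R,3R)-2-[4-(benzyloxy)-3-methoxyphenyl]-3-({[tert-butyl(diphenyl)silyl]oxy}methyl)cyclopropane-1,1-dicarboxylate (the cis-2,3 isomer)
Conditions: [Cu(MeCN)4]PF6 (5 mol%), chiral side-arm-modified bis(oxazoline) ligand (6 mol%), 4 Å molecular sieves, toluene, 0 °C to rt
Reagents that add atoms: none
Why: Asymmetric copper–carbene cyclopropanation with a malonate iodonium ylide, in which the concerted syn addition should carry the (Z) geometry into the cis relationship of C2 and C3 and the chiral bis(oxazoline) ligand on monovalent copper selects the alkene face, the ligand antipode being chosen so that the (2R,3R) isomer forms.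

Step 4
Reactants: 6 cis-cyclopropane diester; 7 formaldehyde
Product: 8 dimethyl (4R,5S)-5-[4-(benzyloxy)-3-methoxyphenyl]-4-({[tert-butyl(diphenyl)silyl]oxy}methyl)oxolane-3,3-dicarboxylate
Conditions: paraformaldehyde in excess as the source of 7, Sc(OTf)3 (10 mol%), 4 Å molecular sieves, ClCH2CH2Cl, 40 °C
Reagents that add atoms: none
Why: Formal (3+2) annulation of a donor–acceptor cyclopropane with an aldehyde, the closest known type being the Lewis-acid-catalysed union of 2-arylcyclopropane-1,1-diesters with aldehydes to 2,5-disubstituted oxolane-3,3-diesters. Sc(OTf)3 chelates the geminal diester and polarises the C2–C4 bond, whose benzylic end is stabilised by ring A; the carbonyl oxygen of formaldehyde attacks C2 of this tight ion pair from the side opposite to C4 (O1–C2), and the malonate enolate carbon C4 then adds to the oxocarbenium carbon C5 (C5–C4). Ring C is the only ring closed, by this aldol-type attack, formally a 5-endo-trig closure onto the oxocarbenium carbon, the same closure that operates in all aldehyde annulations of this class. C2 is the only stereocentre made: it is set by inversion of the cyclopropane carbon (R in 6, S in 8), so the cis cyclopropane should give the 4,5-trans oxolane, which is also the thermodynamically preferred isomer if some ionisation and re-closure occurs; C3 is untouched, and C4 and C5 carry no stereochemistry because the two esters are identical and formaldehyde has no substituent. The step needs cleavage of C2–C4 rather than C3–C4, secured by the aryl donor on C2, and capture by formaldehyde ahead of attack by an ester oxygen or hydroxymethylation of ring A, secured by the excess of the small aldehyde, the methyl esters and the mild Lewis acid; every atom of 6 and of 7 ends up in 8.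

Step 5
Reactants: 8 oxolane diester
Product: 9 methyl (3S,4R,5S)-5-[4-(benzyloxy)-3-methoxyphenyl]-4-({[tert-butyl(diphenyl)silyl]oxy}methyl)oxolane-3-carboxylate (major epimer at the ester-bearing carbon)
Conditions: LiCl, H2O (2 equiv), DMSO, 140 °C
Reagents that add atoms: none
Why: Krapcho dealkoxycarbonylation (chloride demethylates one ester, the carboxylate loses CO2 and the enolate is protonated), which should give the monoester as an epimer mixture with the all-trans isomer predominating; this centre becomes planar again in step 6, so the ratio does not matter.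

Step 6
Reactants: 9 oxolane monoester
Product: 11 methyl (3S,4R,5S)-5-[4-(benzyloxy)-3-methoxyphenyl]-4-({[tert-butyl(diphenyl)silyl]oxy}methyl)-3-hydroxyoxolane-3-carboxylate, via potassium ester enolate 10 (not isolated)
Conditions: KN(SiMe3)2, THF, −78 °C; then 3-phenyl-2-(phenylsulfonyl)oxaziridine, −78 °C; AcOH quench
Reagents that add atoms: 3-phenyl-2-(phenylsulfonyl)oxaziridine, O=S(=O)(c1ccccc1)N1OC1c1ccccc1
Why: Enolate hydroxylation with an N-sulfonyloxaziridine, in which the planar enolate should be oxidised on the ring face opposite to the vicinal silyloxymethyl group on C3, placing the new C4–OH cis to ring A and the ester cis to C9 (C4 as in the target), while the potassium counter-ion and the low temperature suppress addition to the sulfonimine and loss of the ring alkoxide from C5.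

Step 7
Reactants: 11 α-hydroxy ester
Product: 12 (3R,4R,5S)-5-[4-(benzyloxy)-3-methoxyphenyl]-4-({[tert-butyl(diphenyl)silyl]oxy}methyl)-3-(hydroxymethyl)oxolan-3-ol
Conditions: LiBH4, THF, 0 °C to rt
Reagents that add atoms: none
Why: Borohydride reduction of an α-hydroxy ester to the 1,2-diol, which touches no stereocentre and spares the silyl and benzyl ethers.

Step 8
Reactants: 12 diol
Product: 14 (3R,6S,7R)-6-[4-(benzyloxy)-3-methoxyphenyl]-7-({[tert-butyl(diphenyl)silyl]oxy}methyl)-1,5-dioxaspiro[2.4]heptane, via primary tosylate 13 (not isolated)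
Conditions: NaH (2.2 equiv), 1-(4-methylbenzenesulfonyl)imidazole, THF, 0 °C to rt
Reagents that add atoms: none
Why: One-flask sulfonylation of the primary alkoxide and intramolecular Williamson closure (3-exo-tet) by the tertiary alkoxide, which should form the spiro-oxirane with the C4–O bond intact, so the C4 configuration is retained.

Step 9
Reactants: 14 spiro-oxirane; 1 1-(benzyloxy)-4-bromo-2-methoxybenzene
Product: 16 (3S,4R,5S)-5-[4-(benzyloxy)-3-methoxyphenyl]-3-{[4-(benzyloxy)-3-methoxyphenyl]methyl}-4-({[tert-butyl(diphenyl)silyl]oxy}methyl)oxolan-3-ol, via arylmagnesium bromide 15 (not isolated)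
Conditions: 1, Mg turnings, THF, 40 °C; then CuI (copper monoiodide, 10 mol%), 14, THF, −30 to 0 °C; aqueous work-up
Reagents that add atoms: none
Why: Copper-catalysed Grignard opening of a 2,2-disubstituted oxirane, which should occur by SN2 attack at the unsubstituted CH2 terminus (C7') and so gives the tertiary C4 alcohol with retention, the quaternary C4 being untouched.

Step 10
Reactants: 16 silyl ether
Product: 17 (3S,4R,5S)-5-[4-(benzyloxy)-3-methoxyphenyl]-3-{[4-(benzyloxy)-3-methoxyphenyl]methyl}-4-(hydroxymethyl)oxolan-3-ol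
Conditions: Bu4NF, THF, 0 °C to rt
Reagents that add atoms: none
Why: Fluoride-induced cleavage of the silyl ether should free the primary C9 alcohol without affecting the benzyl ethers, the tertiary alcohol or any stereocentre.

Step 11
Reactants: 17 diol
Product: 18 [(2S,3R,4S)-2-[4-(benzyloxy)-3-methoxyphenyl]-4-{[4-(benzyloxy)-3-methoxyphenyl]methyl}-4-hydroxyoxolan-3-yl]methyl acetate
Conditions: Ac2O (1.1 equiv), pyridine, CH2Cl2, 0 °C to rt
Reagents that add atoms: acetic anhydride, CC(=O)OC(C)=O
Why: Acylation with acetic anhydride and pyridine should be selective for the primary C9 alcohol, because the hindered tertiary C4 alcohol is not acetylated without an acyl-transfer catalyst and both phenols are still benzylated.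

Step 12
Reactants: 18 bis(benzyl ether) acetate
Product: 19 olivil monoacetate, [(2S,3R,4S)-4-hydroxy-2-(4-hydroxy-3-methoxyphenyl)-4-[(4-hydroxy-3-methoxyphenyl)methyl]oxolan-3-yl]methyl acetate
Conditions: H2 (1 atm), Pd/C (10 wt%), EtOAc, rt, stopped at full conversion
Reagents that add atoms: none
Why: Hydrogenolysis of the two aryl benzyl ethers, which should be cleaved faster than the cyclic benzylic C2–O1 ether in a neutral aprotic solvent, so the acetate, the tertiary alcohol and all three stereocentres should remain.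

**Compound list**

1 | 1-(benzyloxy)-4-bromo-2-methoxybenzene | COc1cc(Br)ccc1OCc1ccccc1 | starting material
2 | tert-butyl(diphenyl)(prop-2-yn-1-yloxy)silane | C#CCO[Si](c1ccccc1)(c1ccccc1)C(C)(C)C | starting material
3 | tert-butyl({3-[4-(benzyloxy)-3-methoxyphenyl]prop-2-yn-1-yl}oxy)diphenylsilane | COc1cc(C#CCO[Si](c2ccccc2)(c2ccccc2)C(C)(C)C)ccc1OCc1ccccc1 | intermediate
4 | tert-butyl({(2Z)-3-[4-(benzyloxy)-3-methoxyphenyl]prop-2-en-1-yl}oxy)diphenylsilane | COc1cc(/C=C\CO[Si](c2ccccc2)(c2ccccc2)C(C)(C)C)ccc1OCc1ccccc1 | intermediate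
5 | dimethyl 2-(phenyl-λ3-iodanylidene)propanedioate (phenyliodonium ylide of dimethyl malonate) | COC(=O)[C-](C(=O)OC)[I+]c1ccccc1 | starting material
6 | dimethyl (2R,3R)-2-[4-(benzyloxy)-3-methoxyphenyl]-3-({[tert-butyl(diphenyl)silyl]oxy}methyl)cyclopropane-1,1-dicarboxylate | COC(=O)C1(C(=O)OC)[C@@H](c2ccc(OCc3ccccc3)c(OC)c2)[C@H]1CO[Si](c1ccccc1)(c1ccccc1)C(C)(C)C | intermediate
7 | formaldehyde (supplied as paraformaldehyde) | C=O | starting material
8 | dimethyl (4R,5S)-5-[4-(benzyloxy)-3-methoxyphenyl]-4-({[tert-butyl(diphenyl)silyl]oxy}methyl)oxolane-3,3-dicarboxylate | COC(=O)C1(C(=O)OC)CO[C@H](c2ccc(OCc3ccccc3)c(OC)c2)[C@H]1CO[Si](c1ccccc1)(c1ccccc1)C(C)(C)C | intermediate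
9 | methyl (3S,4R,5S)-5-[4-(benzyloxy)-3-methoxyphenyl]-4-({[tert-butyl(diphenyl)silyl]oxy}methyl)oxolane-3-carboxylate (major epimer) | COC(=O)[C@@H]1CO[C@H](c2ccc(OCc3ccccc3)c(OC)c2)[C@H]1CO[Si](c1ccccc1)(c1ccccc1)C(C)(C)C | intermediate
10 | potassium enolate of 9 | COC([O-])=C1CO[C@H](c2ccc(OCc3ccccc3)c(OC)c2)[C@H]1CO[Si](c1ccccc1)(c1ccccc1)C(C)(C)C.[K+] | intermediate
11 | methyl (3S,4R,5S)-5-[4-(benzyloxy)-3-methoxyphenyl]-4-({[tert-butyl(diphenyl)silyl]oxy}methyl)-3-hydroxyoxolane-3-carboxylate | COC(=O)[C@@]1(O)CO[C@H](c2ccc(OCc3ccccc3)c(OC)c2)[C@H]1CO[Si](c1ccccc1)(c1ccccc1)C(C)(C)C | intermediate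
12 | (3R,4R,5S)-5-[4-(benzyloxy)-3-methoxyphenyl]-4-({[tert-butyl(diphenyl)silyl]oxy}methyl)-3-(hydroxymethyl)oxolan-3-ol | OC[C@@]1(O)CO[C@H](c2ccc(OCc3ccccc3)c(OC)c2)[C@H]1CO[Si](c1ccccc1)(c1ccccc1)C(C)(C)C | intermediate
13 | [(3S,4R,5S)-5-[4-(benzyloxy)-3-methoxyphenyl]-4-({[tert-butyl(diphenyl)silyl]oxy}methyl)-3-hydroxyoxolan-3-yl]methyl 4-methylbenzenesulfonate | Cc1ccc(cc1)S(=O)(=O)OC[C@@]1(O)CO[C@H](c2ccc(OCc3ccccc3)c(OC)c2)[C@H]1CO[Si](c1ccccc1)(c1ccccc1)C(C)(C)C | intermediate
14 | (3R,6S,7R)-6-[4-(benzyloxy)-3-methoxyphenyl]-7-({[tert-butyl(diphenyl)silyl]oxy}methyl)-1,5-dioxaspiro[2.4]heptane | O1C[C@]12CO[C@H](c1ccc(OCc3ccccc3)c(OC)c1)[C@H]2CO[Si](c1ccccc1)(c1ccccc1)C(C)(C)C | intermediate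
15 | [4-(benzyloxy)-3-methoxyphenyl]magnesium bromide | COc1cc([Mg]Br)ccc1OCc1ccccc1 | intermediate
16 | (3S,4R,5S)-5-[4-(benzyloxy)-3-methoxyphenyl]-3-{[4-(benzyloxy)-3-methoxyphenyl]methyl}-4-({[tert-butyl(diphenyl)silyl]oxy}methyl)oxolan-3-ol | COc1cc(C[C@@]2(O)CO[C@H](c3ccc(OCc4ccccc4)c(OC)c3)[C@H]2CO[Si](c2ccccc2)(c2ccccc2)C(C)(C)C)ccc1OCc1ccccc1 | intermediate
17 | (3S,4R,5S)-5-[4-(benzyloxy)-3-methoxyphenyl]-3-{[4-(benzyloxy)-3-methoxyphenyl]methyl}-4-(hydroxymethyl)oxolan-3-ol | COc1cc(C[C@@]2(O)CO[C@H](c3ccc(OCc4ccccc4)c(OC)c3)[C@H]2CO)ccc1OCc1ccccc1 | intermediate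
18 | [(2S,3R,4S)-2-[4-(benzyloxy)-3-methoxyphenyl]-4-{[4-(benzyloxy)-3-methoxyphenyl]methyl}-4-hydroxyoxolan-3-yl]methyl acetate | COc1cc(C[C@@]2(O)CO[C@H](c3ccc(OCc4ccccc4)c(OC)c3)[C@H]2COC(C)=O)ccc1OCc1ccccc1 | intermediate
19 | olivil monoacetate, [(2S,3R,4S)-4-hydroxy-2-(4-hydroxy-3-methoxyphenyl)-4-[(4-hydroxy-3-methoxyphenyl)methyl]oxolan-3-yl]methyl acetate | COc1cc(C[C@@]2(O)CO[C@H](c3ccc(O)c(OC)c3)[C@H]2COC(C)=O)ccc1O | target

**Step count and risks**

Total step count: 12. Longest linear sequence: 12 steps (from 1 and 2 to 19; the arylmagnesium reagent 15 is made from 1 inside step 9).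

Steps most likely to fail:

Step 4 (key annulation). Lewis-acid-induced oligomerisation of formaldehyde and electrophilic hydroxymethylation of the electron-rich ring A may outrun capture of the ring-opened ion pair, and cis-to-trans isomerisation of the cyclopropane before capture would erode the 4,5-trans selectivity. The fallback sets out from 6 and comes back at 8, making the two bonds one after the other. Sc(OTf)3-catalysed ring-opening of 6 with methanol (SN2 at the benzylic carbon) should give the methyl ether dimethyl 2-[(1S,2R)-1-[4-(benzyloxy)-3-methoxyphenyl]-3-{[tert-butyl(diphenyl)silyl]oxy}-1-methoxypropan-2-yl]propanedioate F1. Base-catalysed hydroxymethylation of its malonate C–H with 7 (K2CO3, THF) should give dimethyl 2-[(1S,2R)-1-[4-(benzyloxy)-3-methoxyphenyl]-3-{[tert-butyl(diphenyl)silyl]oxy}-1-methoxypropan-2-yl]-2-(hydroxymethyl)propanedioate F2. BF3·OEt2 in CH2Cl2 at low temperature should then ionise the benzylic methyl ether and let the primary hydroxyl close ring C with loss of methanol. This closure runs through the benzylic cation, so the benzylic configuration of F1 and F2 is immaterial and the trans arrangement of ring A and C9 should be favoured, giving 8.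

Step 3 (asymmetric cyclopropanation). Enantio-induction may be incomplete on a cis alkene that carries a bulky allylic silyl ether, and the copper Lewis acid may ring-open or isomerise the very electron-rich cis cyclopropane. The fallback sets out from 1 and comes back at 8, with an organocatalytic cyclopropanation of known facial sense. Mizoroki–Heck reaction of 1 with acrolein (Pd(OAc)2, Bu4NCl, NaHCO3, DMF) should give (2E)-3-[4-(benzyloxy)-3-methoxyphenyl]prop-2-enal F3. Iminium-catalysed Michael-initiated ring closure with dimethyl bromomalonate ((S)-α,α-diphenylprolinol trimethylsilyl ether, Et3N, CH2Cl2, 0 °C) should give dimethyl (2S,3R)-2-[4-(benzyloxy)-3-methoxyphenyl]-3-formylcyclopropane-1,1-dicarboxylate F4. The malonate is expected to add to the Si face of the aryl-bearing β-carbon and the enamine carbon then closes the ring trans to the aryl group, which fixes the future C3 in the required sense. NaBH4 in MeOH at −40 °C should give dimethyl (2S,3R)-2-[4-(benzyloxy)-3-methoxyphenyl]-3-(hydroxymethyl)cyclopropane-1,1-dicarboxylate F5. It is silylated in the same flask (tert-butyl(chloro)diphenylsilane, imidazole) before it can lactonise, to give the trans cyclopropane dimethyl (2S,3R)-2-[4-(benzyloxy)-3-methoxyphenyl]-3-({[tert-butyl(diphenyl)silyl]oxy}methyl)cyclopropane-1,1-dicarboxylate F6. Under the conditions of step 4, F6 and 7 should give, by inversion at the benzylic carbon, the 4,5-cis oxolane dimethyl (4R,5R)-5-[4-(benzyloxy)-3-methoxyphenyl]-4-({[tert-butyl(diphenyl)silyl]oxy}methyl)oxolane-3,3-dicarboxylate F7. BF3·OEt2 in CH2Cl2 should then epimerise F7 at the benzylic ether carbon by reversible ionisation of the C2–O1 bond, and the equilibrium should favour the 4,5-trans isomer 8.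

Step 6 (enolate hydroxylation). The ester enolate may ring-open by E1cB expulsion of the ring alkoxide at C5, and oxygen transfer may show insufficient facial selectivity. The fallback sets out from 9 and comes back at 14, by-passing steps 6 to 8 through an alkene instead of an enolate. LiBH4 reduction of 9 (THF, rt) should give [(3R,4R,5S)-5-[4-(benzyloxy)-3-methoxyphenyl]-4-({[tert-butyl(diphenyl)silyl]oxy}methyl)oxolan-3-yl]methanol F8. Appel-type iodination (iodine, PPh3, imidazole) should give tert-butyl{[(2S,3R,4S)-2-[4-(benzyloxy)-3-methoxyphenyl]-4-(iodomethyl)oxolan-3-yl]methoxy}diphenylsilane F9. E2 elimination with KOtBu in THF should give the exocyclic alkene tert-butyl{[(2S,3R)-2-[4-(benzyloxy)-3-methoxyphenyl]-4-methylideneoxolan-3-yl]methoxy}diphenylsilane F10. Epoxidation of F10 with dimethyldioxirane in acetone at 0 °C should occur on the face opposite to the silyloxymethyl group on C3 and give the spiro-oxirane 14.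

Further compounds
F1 | step 4 | dimethyl 2-[(1S,2R)-1-[4-(benzyloxy)-3-methoxyphenyl]-3-{[tert-butyl(diphenyl)silyl]oxy}-1-methoxypropan-2-yl]propanedioate | CO[C@H](c1ccc(OCc2ccccc2)c(OC)c1)[C@@H](CO[Si](c1ccccc1)(c1ccccc1)C(C)(C)C)C(C(=O)OC)C(=O)OC
F2 | step 4 | dimethyl 2-[(1S,2R)-1-[4-(benzyloxy)-3-methoxyphenyl]-3-{[tert-butyl(diphenyl)silyl]oxy}-1-methoxypropan-2-yl]-2-(hydroxymethyl)propanedioate | CO[C@H](c1ccc(OCc2ccccc2)c(OC)c1)[C@@H](CO[Si](c1ccccc1)(c1ccccc1)C(C)(C)C)C(CO)(C(=O)OC)C(=O)OC
F3 | step 3 | (2E)-3-[4-(benzyloxy)-3-methoxyphenyl]prop-2-enal | O=C/C=C/c1ccc(OCc2ccccc2)c(OC)c1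
F4 | step 3 | dimethyl (2S,3R)-2-[4-(benzyloxy)-3-methoxyphenyl]-3-formylcyclopropane-1,1-dicarboxylate | COC(=O)C1(C(=O)OC)[C@H](c2ccc(OCc3ccccc3)c(OC)c2)[C@H]1C=O
F5 | step 3 | dimethyl (2S,3R)-2-[4-(benzyloxy)-3-methoxyphenyl]-3-(hydroxymethyl)cyclopropane-1,1-dicarboxylate | COC(=O)C1(C(=O)OC)[C@H](c2ccc(OCc3ccccc3)c(OC)c2)[C@H]1CO
F6 | step 3 | dimethyl (2S,3R)-2-[4-(benzyloxy)-3-methoxyphenyl]-3-({[tert-butyl(diphenyl)silyl]oxy}methyl)cyclopropane-1,1-dicarboxylate | COC(=O)C1(C(=O)OC)[C@H](c2ccc(OCc3ccccc3)c(OC)c2)[C@H]1CO[Si](c1ccccc1)(c1ccccc1)C(C)(C)C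
F7 | step 3 | dimethyl (4R,5R)-5-[4-(benzyloxy)-3-methoxyphenyl]-4-({[tert-butyl(diphenyl)silyl]oxy}methyl)oxolane-3,3-dicarboxylate | COC(=O)C1(C(=O)OC)CO[C@@H](c2ccc(OCc3ccccc3)c(OC)c2)[C@H]1CO[Si](c1ccccc1)(c1ccccc1)C(C)(C)C
F8 | step 6 | [(3R,4R,5S)-5-[4-(benzyloxy)-3-methoxyphenyl]-4-({[tert-butyl(diphenyl)silyl]oxy}methyl)oxolan-3-yl]methanol | OC[C@@H]1CO[C@H](c2ccc(OCc3ccccc3)c(OC)c2)[C@H]1CO[Si](c1ccccc1)(c1ccccc1)C(C)(C)C
F9 | step 6 | tert-butyl{[(2S,3R,4S)-2-[4-(benzyloxy)-3-methoxyphenyl]-4-(iodomethyl)oxolan-3-yl]methoxy}diphenylsilane | IC[C@@H]1CO[C@H](c2ccc(OCc3ccccc3)c(OC)c2)[C@H]1CO[Si](c1ccccc1)(c1ccccc1)C(C)(C)C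
F10 | step 6 | tert-butyl{[(2S,3R)-2-[4-(benzyloxy)-3-methoxyphenyl]-4-methylideneoxolan-3-yl]methoxy}diphenylsilane | C=C1CO[C@H](c2ccc(OCc3ccccc3)c(OC)c2)[C@H]1CO[Si](c1ccccc1)(c1ccccc1)C(C)(C)C
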